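**Remark on the chemistry.** The target has no stereocentre and no double bond with a configuration to set. The atom mapping of the key step was checked and needed no correction (pyranone C2 → C8a, C3 → C4a; diazo carbon → C8; acyl carbon → C5; alkyne carbons → C6 and C7). Only protecting groups, reagents and starting materials were changed.

## Structural features

The target is an isoflavone: benzo ring A is fused through the C4a–C8a bond to pyranone ring C, and ring B hangs on C3 through the C3–C1' bond. Ring A is a phloroglucinol unit with OH at C5 (hydrogen-bonded to the C4 carbonyl), a 3-hydroxy-3-methylbutyl chain at C6, OH at C7 and hydrogen at C8. Ring B is a resorcinol with OH at C2' and C4' and a prenyl group at C3' between them. The tertiary alcohol sits two carbons from ring A between two phenols and can ionise under acid to close a 2,2-dimethylchroman. The prenyl alkene, ortho to two phenols, can do the same and is also open to electrophiles, oxidants and hydrogenation. C2 of ring C is an acceptor whose attack by hydroxide opens the pyranone. The real difficulty is regiochemical: the chain must go to C6 and not C8 of a ring whose three oxygens make these positions nearly equivalent in classical closures of ring C. The key step exploits the row C5(OH)–C6(chain)–C7(O) beside the shared C4a–C8a bond. That row is what a ketene carbon (C5) and the two carbons of an ynol ether (C6, C7) leave when a vinylketene is annulated onto the C2=C3 bond of a 4-pyranone that already carries O1 and ring B.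

## Logic of the disconnections

**27 to 26 to 25.** The two aryl O–CH2 acetal bonds, the tertiary O–Si bond and the aryl O–Si bond at O7 are cut. Every hydroxyl except the chelated 5-OH must be masked while a ketene is in the flask. The tertiary hydroxyl is carried as a triethylsilyl ether and not as an acetal, so the last acid step only has to cleave two phenolic acetals and one labile silyl ether. The forward demand is fluoride first (O7), then brief dilute acid that does not ionise the tertiary alcohol or protonate the prenyl alkene.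

**25 to 14 and 21.** Four bonds are cut: C8–C8a, C5–C6, C7–C8 and C4a–C5. Ring A disappears; what remains is a pyranone that already holds O1, the C4 carbonyl and ring B, and an acyclic alkyne that holds the chain. Because O1 is in place before ring A exists, no 8-alkyl isomer can arise. The forward step must generate the ketene from 14 without exciting the pyranone, and the cycloaddition with 21 must be head-to-tail.

**14 to 12 to 11.** The CO–CHN2 bond is cut back to a carboxylic acid, and the acid to its methyl ester. A diazomethyl ketone comes from C-acylation of a diazomethane equivalent. The forward step must activate 12 without HCl (acetals, prenyl alkene), so mixed anhydride 13 and (trimethylsilyl)diazomethane replace an acid chloride and diazomethane. The ester must be hydrolysed without hydroxide opening the pyranone.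

**11 to 10 and 7.** The bond between pyranone C5 and ring B C1' (the future C3–C1') is cut. An sp2–sp2 cross-coupling joins two one-ring fragments convergently. The enol triflate must survive the base, and the ortho-alkoxy boronate must transmetalate before it protodeboronates.

**10 to 9 to 8.** The S–O bond and the ester C–O bond are cut. Compound 8 is commercial and already has the enolic oxygen and the carboxyl group on the right pyranone carbons.

**7 to 5 to 2 (with 3) to 1.** The C–B bond, the aryl–prenyl C–C bond and two O–CH2 bonds are cut. Two consecutive directed ortho-metalations do the work: first between the two acetal oxygens of 2 (through 4), then at the only kind of ortho hydrogen left in the symmetrical 5 (through 6). Starting from 1 avoids an amide-base metalation next to a C–Br bond. The prenylation must be SN2 and not SN2'.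

**21 to 18 to 17 to 15.** The C(sp)–O bond, the tertiary O–Si bond and the two C–CH3 bonds are cut. The alkyne carbon of 18 is oxygenated through 19 and 20 and silylated on oxygen. Double methyl addition to 15 (through 16) makes the tertiary carbinol in one step.

## Other disconnections considered

**Alternative 1:** The cut is C3–C1' together with O1–C2, made after a 1,2-aryl shift. The precursor is the 2'-hydroxychalcone (E)-3-[3-bromo-2,4-bis(methoxymethoxy)phenyl]-1-[2-hydroxy-5-(3-hydroxy-3-methylbutyl)-4,6-bis(methoxymethoxy)phenyl]prop-2-en-1-one A1.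
- Forward key step: Tl(NO3)3 in methanol and trimethyl orthoformate oxythallates the enone of A1, ring B migrates from the beta to the alpha carbon, and mild acid closes the acetal onto the phenol to give 3-[3-bromo-2,4-bis(methoxymethoxy)phenyl]-6-(3-hydroxy-3-methylbutyl)-5,7-bis(methoxymethoxy)chromen-4-one A2.
- In its favour: the aryl shift is established chemistry for isoflavones, the electron-rich ring B migrates readily, and one flask forms both C3–C1' and ring C. On certainty of the key step this alternative is better than the chosen plan.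
- Against it here: a stoichiometric trivalent thallium salt is at odds with a safe route. The prenyl alkene would be oxythallated, so A2 carries bromine and needs a late prenyl cross-coupling between two acetal oxygens, with linear versus branched selectivity to control. The acetophenone half of A1 needs its free hydroxyl para to the chain, so the 6-alkyl versus 8-alkyl question is only moved into the synthesis of A1.
- Comparison: structurally it does not use the C5–C6–C7 pattern. Mechanistically it is the safer bet. In step economy it pays for the placeholder and for regiocontrol in ring A, and should be longer overall.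

**Alternative 2:** The cut is O1–C8a and C4–C4a. The partners are the aryne precursor 3,5-bis(methoxymethoxy)-4-[3-(methoxymethoxy)-3-methylbutyl]-2-(trimethylsilyl)phenyl trifluoromethanesulfonate A3 and the formylated arylacetate methyl 2-[2,4-bis(methoxymethoxy)-3-(3-methylbut-2-en-1-yl)phenyl]-3-hydroxyprop-2-enoate A4.
- Forward key step: CsF releases the aryne from A3, the enol oxygen of A4 adds at C8a, and the C4a anion attacks the ester to give 3-[2,4-bis(methoxymethoxy)-3-(3-methylbut-2-enyl)phenyl]-6-[3-(methoxymethoxy)-3-methylbutyl]-5,7-bis(methoxymethoxy)chromen-4-one A5.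
- In its favour: it is fully convergent, needs no light, and leaves one deprotection after the key step, which is better than the chosen plan's two. The C5 alkoxy group of the aryne steers the nucleophile to the distal carbon. A3 derives from a symmetrical 2-alkylphloroglucinol whose oxygen para to the chain is unique, so the 6/8 problem is solved as cleanly as in the chosen plan; on this point the two are equal.
- Against it here: the enolate of A4 is ambident, and C-arylation with insertion into the C–C bond is the usual course of arynes with beta-dicarbonyl compounds. The aryl anion can also be protonated before it reaches the ester. A3 is a hexasubstituted benzene that needs a silylation and triflation sequence on a crowded ring.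
- Comparison: both plans rest on an unproven step. The chosen plan draws its regiocontrol from the fixed polarity of an ynol ether, whereas this one needs O- over C-selectivity that the substrate does not enforce. Total step counts should be similar.

**Alternative 3:** The cut is through ring B (C5'–C6', C2'–C3', C4'–C5', C1'–C2'). The partners are the diazo enone 3-[(1E)-4-diazo-3-oxobut-1-en-1-yl]-6-[3-(methoxymethoxy)-3-methylbutyl]-5,7-bis(methoxymethoxy)-4H-chromen-4-one A6 and the ynol ether triisopropyl[(5-methylhex-4-en-1-yn-1-yl)oxy]silane A7.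
- Forward key step: Wolff rearrangement of A6 gives a vinylketene that adds A7 and electrocyclises to 3-[2-hydroxy-3-(3-methylbut-2-enyl)-4-(triisopropylsilyloxy)phenyl]-6-[3-(methoxymethoxy)-3-methylbutyl]-5,7-bis(methoxymethoxy)chromen-4-one A8.
- In its favour: A6 is an acyclic unsaturated diazomethyl ketone, exactly the substrate class of the known benzannulation. In precedent this alternative is better than the chosen plan. It sets OH, prenyl and oxygen of ring B in one step.
- Against it here: rings A and C must be made first by classical means, so the 6/8 problem is untouched. A7 is a skipped enyne whose doubly activated CH2 invites isomerisation during ynolate formation. The chromone of A6 is itself a chromophore and an acceptor.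
- Comparison: the same reaction type is spent on ring B, where two ortho-metalations already give the pattern in three steps. The chosen plan spends it on ring A, where regiochemistry is hard. This alternative should be longer.

Key step: step 12

## Route

**Step 1**
Reactants: 1 resorcinol
Product: 2 1,3-bis(methoxymethoxy)benzene
Conditions: CH2(OMe)2, AcCl, ZnBr2 (0.01 mol %), PhMe, 25 °C; then 1, i-Pr2NEt, 0 → 25 °C
Reagents that add atoms: chloromethyl methyl ether, COCCl (generated in the flask from dimethoxymethane, COCOC, and acetyl chloride, CC(=O)Cl)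
Why: O-alkylation of both phenols to the acetals; making the chloro ether in solution avoids handling the neat carcinogen and keeps it free of bis(chloromethyl) ether.

**Step 2**
Reactants: 2 1,3-bis(methoxymethoxy)benzene; 3 1-bromo-3-methylbut-2-ene
Product: 5 1,3-bis(methoxymethoxy)-2-(3-methylbut-2-en-1-yl)benzene, via aryllithium 4 (not isolated)
Conditions: n-BuLi, THF, 0 → 25 °C; CuI (10 mol %), then 3, −78 → 0 °C
Reagents that add atoms: none
Why: Directed ortho-metalation at the doubly activated C2, then copper-mediated SN2 allylation; attack at the unsubstituted allyl terminus avoids a quaternary centre.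

**Step 3**
Reactants: 5 1,3-bis(methoxymethoxy)-2-(3-methylbut-2-en-1-yl)benzene
Product: 7 2-[2,4-bis(methoxymethoxy)-3-(3-methylbut-2-en-1-yl)phenyl]-4,4,5,5-tetramethyl-1,3,2-dioxaborolane, via aryllithium 6 (not isolated)
Conditions: n-BuLi, TMEDA, THF, −20 → 0 °C; i-PrOBpin, −78 → 25 °C
Reagents that add atoms: 2-isopropoxy-4,4,5,5-tetramethyl-1,3,2-dioxaborolane, CC(C)OB1OC(C)(C)C(C)(C)O1
Why: Second directed ortho-metalation; 5 is symmetrical, so only one kind of ortho hydrogen exists, and chelation by the acetal should outrun deprotonation of the allylic CH2; borylation of the aryllithium.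

**Step 4**
Reactants: 8 5-hydroxy-4-oxo-4H-pyran-2-carboxylic acid (comenic acid)
Product: 9 methyl 5-hydroxy-4-oxo-4H-pyran-2-carboxylate
Conditions: MeOH, H2SO4 (cat.), reflux
Reagents that add atoms: methanol, CO
Why: Fischer esterification; the enolic 5-OH is not alkylated under acid.

**Step 5**
Reactants: 9 methyl 5-hydroxy-4-oxo-4H-pyran-2-carboxylate
Product: 10 methyl 4-oxo-5-{[(trifluoromethyl)sulfonyl]oxy}-4H-pyran-2-carboxylate
Conditions: PhNTf2, Et3N, CH2Cl2, 0 → 25 °C
Reagents that add atoms: N-phenylbis(trifluoromethanesulfonimide), O=S(=O)(N(c1ccccc1)S(=O)(=O)C(F)(F)F)C(F)(F)F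
Why: O-sulfonylation of the acidic enol; the crystalline triflimide is milder and safer than triflic anhydride.

**Step 6**
Reactants: 10 methyl 4-oxo-5-{[(trifluoromethyl)sulfonyl]oxy}-4H-pyran-2-carboxylate; 7 2-[2,4-bis(methoxymethoxy)-3-(3-methylbut-2-en-1-yl)phenyl]-4,4,5,5-tetramethyl-1,3,2-dioxaborolane
Product: 11 methyl 5-[2,4-bis(methoxymethoxy)-3-(3-methylbut-2-en-1-yl)phenyl]-4-oxo-4H-pyran-2-carboxylate
Conditions: Pd(dppf)Cl2 (5 mol %), K3PO4, 1,4-dioxane/H2O (20:1), 70 °C
Reagents that add atoms: none
Why: Suzuki–Miyaura coupling; the electron-poor enol triflate adds readily to zerovalent palladium, and the mild phosphate base with little water limits triflate and ester hydrolysis.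

**Step 7**
Reactants: 11 methyl 5-[2,4-bis(methoxymethoxy)-3-(3-methylbut-2-en-1-yl)phenyl]-4-oxo-4H-pyran-2-carboxylate
Product: 12 5-[2,4-bis(methoxymethoxy)-3-(3-methylbut-2-en-1-yl)phenyl]-4-oxo-4H-pyran-2-carboxylic acid
Conditions: LiOH·H2O (1.1 equiv), THF/H2O, 0 °C; 1 M HCl to pH 3, 0 °C
Reagents that add atoms: lithium hydroxide, [Li+].[OH-]
Why: Saponification of an ester activated by the ring oxygen should be fast at 0 °C with one equivalent of base; the carboxylate formed then deactivates the pyranone towards further hydroxide, and brief cold acidification spares the acetals.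

**Step 8**
Reactants: 12 5-[2,4-bis(methoxymethoxy)-3-(3-methylbut-2-en-1-yl)phenyl]-4-oxo-4H-pyran-2-carboxylic acid
Product: 14 5-[2,4-bis(methoxymethoxy)-3-(3-methylbut-2-en-1-yl)phenyl]-2-(2-diazoacetyl)-4H-pyran-4-one, via mixed carbonic anhydride 13 (not isolated)
Conditions: ClCO2Et, Et3N, THF, −15 °C; Me3SiCHN2 (2 equiv), MeCN, 0 → 25 °C
Reagents that add atoms: (trimethylsilyl)diazomethane, C[Si](C)(C)C=[N+]=[N-]
Why: C-acylation of a diazoalkane by a mixed anhydride (first stage of an Arndt–Eistert sequence); the silyl group is lost to the carbonate leaving group, no HCl is formed, and explosive diazomethane is avoided.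

**Step 9**
Reactants: 15 ethyl pent-4-ynoate
Product: 17 2-methylhex-5-yn-2-ol, via hex-5-yn-2-one 16 (not isolated)
Conditions: MeMgBr (3.2 equiv), THF, 0 → 25 °C; aq. NH4Cl
Reagents that add atoms: methylmagnesium bromide, C[Mg]Br
Why: Double Grignard addition to the ester; any alkynyl C–H that is deprotonated is restored on work-up.

**Step 10**
Reactants: 17 2-methylhex-5-yn-2-ol
Product: 18 triethyl[(2-methylhex-5-yn-2-yl)oxy]silane
Conditions: Et3SiOTf, 2,6-lutidine, CH2Cl2, 0 °C
Reagents that add atoms: triethylsilyl trifluoromethanesulfonate, CC[Si](CC)(CC)OS(=O)(=O)C(F)(F)F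
Why: Silyl triflate with a hindered base silylates tertiary alcohols; the silyl ether is inert to ketenes and to the strong base of the next step and is removed at the end without forcing acid.

**Step 11**
Reactants: 18 triethyl[(2-methylhex-5-yn-2-yl)oxy]silane
Product: 21 triisopropyl({5-methyl-5-[(triethylsilyl)oxy]hex-1-yn-1-yl}oxy)silane, via lithium acetylide 19 (not isolated), via lithium ynolate 20 (not isolated)
Conditions: LiN(SiMe3)2 (2.2 equiv), THF, −78 °C; t-BuOOH (1.0 equiv, in decane), −78 → 0 °C; i-Pr3SiOTf, −78 °C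
Reagents that add atoms: tert-butyl hydroperoxide, CC(C)(C)OO; triisopropylsilyl trifluoromethanesulfonate, CC(C)[Si](OS(=O)(=O)C(F)(F)F)(C(C)C)C(C)C
Why: The acetylide attacks the peroxide oxygen of lithium tert-butyl peroxide to give the ynolate, and the hard, bulky silyl triflate traps it on oxygen to give a triisopropylsilyl ynol ether stable enough for fast chromatography.

**Step 12**
Reactants: 14 5-[2,4-bis(methoxymethoxy)-3-(3-methylbut-2-en-1-yl)phenyl]-2-(2-diazoacetyl)-4H-pyran-4-one; 21 triisopropyl({5-methyl-5-[(triethylsilyl)oxy]hex-1-yn-1-yl}oxy)silane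
Product: 25 3-[2,4-bis(methoxymethoxy)-3-(3-methylbut-2-en-1-yl)phenyl]-5-hydroxy-6-{3-methyl-3-[(triethylsilyl)oxy]butyl}-7-[(triisopropylsilyl)oxy]-4H-chromen-4-one, via pyranonyl ketene 22 (not isolated), via cyclobutenone 23 (not isolated), via dienylketene 24 (not isolated)
Conditions: 21 (1.5 equiv), degassed PhMe (0.05 M), hν (405–450 nm LEDs), 25 °C until N2 evolution ends; then 90 °C, dark
Reagents that add atoms: none
Why: Proposed new method: visible light excites the n–π* band of the diazoketone in 14 (the pyranone and the product absorb at shorter wavelength), N2 leaves and the pyranon-2-yl group migrates to the diazo carbon (Wolff rearrangement, C8–C8a), giving ketene 22 whose carbonyl carbon is the future C5. The electron-rich, chain-bearing carbon of ynol ether 21 attacks that carbonyl carbon and the (2+2) cycloaddition closes to the 3-siloxycyclobutenone 23 (C5–C6 and C7–C8); this polarity match puts the chain at C6 and the silyloxy group at C7. Warming in the dark opens 23 reversibly by four-electron conrotatory cleavage to dienylketene 24, and the isomer with the pyranone cis to the ketene closes ring A by thermal six-electron disrotatory electrocyclisation onto pyranone C3 (C4a–C5), after which a proton shift from C4a to oxygen gives the chelated C5 phenol and restores the pyranone. The closest known reaction type is the second-generation Danheiser benzannulation of aryl and heteroaryl diazomethyl ketones with siloxyalkynes; a 4-pyranone as the annulated ring is the untested element. It should be feasible because the pyranone C2=C3 bond has little aromatic stabilisation to lose and C3 is the nucleophilic carbon of a vinylogous ester, matched to the electrophilic ketene carbon. No stereocentre is set (23 is racemic and its stereocentre disappears). The step needs capture of the ketene by 21 in preference to the remote prenyl alkene (secured by the far higher nucleophilicity and the excess of the ynol ether), head-to-tail cycloaddition (secured by the ynol ether polarity), and one site of ring closure (C3 is the only terminus in reach and O1 is already in place, so no 8-alkyl isomer can form). No silver salt is used, because silver salts activate siloxyalkynes towards (2+2) addition to enones such as the pyranone.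

**Step 13**
Reactants: 25 3-[2,4-bis(methoxymethoxy)-3-(3-methylbut-2-en-1-yl)phenyl]-5-hydroxy-6-{3-methyl-3-[(triethylsilyl)oxy]butyl}-7-[(triisopropylsilyl)oxy]-4H-chromen-4-one
Product: 26 3-[2,4-bis(methoxymethoxy)-3-(3-methylbut-2-en-1-yl)phenyl]-5,7-dihydroxy-6-{3-methyl-3-[(triethylsilyl)oxy]butyl}-4H-chromen-4-one
Conditions: Bu4NF (1.1 equiv), AcOH (1.1 equiv), THF, 0 °C
Reagents that add atoms: none
Why: Fluoride cleaves the aryl silyl ether (phenoxide leaving group) much faster than the hindered tertiary alkyl silyl ether; the acetic acid buffer protects the base-sensitive chromone, and any loss of the triethylsilyl group here is harmless because step 14 removes it.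

**Step 14**
Reactants: 26 3-[2,4-bis(methoxymethoxy)-3-(3-methylbut-2-en-1-yl)phenyl]-5,7-dihydroxy-6-{3-methyl-3-[(triethylsilyl)oxy]butyl}-4H-chromen-4-one
Product: 27 3-[2,4-dihydroxy-3-(3-methylbut-2-en-1-yl)phenyl]-5,7-dihydroxy-6-(3-hydroxy-3-methylbutyl)-4H-chromen-4-one (CNP0076924.0)
Conditions: 3 M aq. HCl, MeOH/THF, 25 → 40 °C, stopped when the acetals are gone
Reagents that add atoms: none
Why: Acid-catalysed transacetalisation to methanol removes the two phenolic methoxymethyl groups and methanolysis removes the triethylsilyl ether; both are faster than ionisation of the tertiary alcohol or protonation of the trisubstituted alkene in dilute acid.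

## Compound list

1 | resorcinol | Oc1cccc(O)c1 | starting material
2 | 1,3-bis(methoxymethoxy)benzene | COCOc1cccc(OCOC)c1 | intermediate
3 | 1-bromo-3-methylbut-2-ene (prenyl bromide) | CC(C)=CCBr | starting material
4 | [2,6-bis(methoxymethoxy)phenyl]lithium | [Li]c1c(OCOC)cccc1OCOC | intermediate (not isolated)
5 | 1,3-bis(methoxymethoxy)-2-(3-methylbut-2-en-1-yl)benzene | COCOc1cccc(OCOC)c1CC=C(C)C | intermediate
6 | [2,4-bis(methoxymethoxy)-3-(3-methylbut-2-en-1-yl)phenyl]lithium | [Li]c1ccc(OCOC)c(CC=C(C)C)c1OCOC | intermediate (not isolated)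
7 | 2-[2,4-bis(methoxymethoxy)-3-(3-methylbut-2-en-1-yl)phenyl]-4,4,5,5-tetramethyl-1,3,2-dioxaborolane | COCOc1ccc(B2OC(C)(C)C(C)(C)O2)c(OCOC)c1CC=C(C)C | intermediate
8 | 5-hydroxy-4-oxo-4H-pyran-2-carboxylic acid (comenic acid) | O=C(O)c1cc(=O)c(O)co1 | starting material
9 | methyl 5-hydroxy-4-oxo-4H-pyran-2-carboxylate | COC(=O)c1cc(=O)c(O)co1 | intermediate
10 | methyl 4-oxo-5-{[(trifluoromethyl)sulfonyl]oxy}-4H-pyran-2-carboxylate | COC(=O)c1cc(=O)c(OS(=O)(=O)C(F)(F)F)co1 | intermediate
11 | methyl 5-[2,4-bis(methoxymethoxy)-3-(3-methylbut-2-en-1-yl)phenyl]-4-oxo-4H-pyran-2-carboxylate | COC(=O)c1cc(=O)c(-c2ccc(OCOC)c(CC=C(C)C)c2OCOC)co1 | intermediate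
12 | 5-[2,4-bis(methoxymethoxy)-3-(3-methylbut-2-en-1-yl)phenyl]-4-oxo-4H-pyran-2-carboxylic acid | O=C(O)c1cc(=O)c(-c2ccc(OCOC)c(CC=C(C)C)c2OCOC)co1 | intermediate
13 | ethyl carbonic anhydride of acid 12 | CCOC(=O)OC(=O)c1cc(=O)c(-c2ccc(OCOC)c(CC=C(C)C)c2OCOC)co1 | intermediate (not isolated)
14 | 5-[2,4-bis(methoxymethoxy)-3-(3-methylbut-2-en-1-yl)phenyl]-2-(2-diazoacetyl)-4H-pyran-4-one | [N-]=[N+]=CC(=O)c1cc(=O)c(-c2ccc(OCOC)c(CC=C(C)C)c2OCOC)co1 | intermediate
15 | ethyl pent-4-ynoate | C#CCCC(=O)OCC | starting material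
16 | hex-5-yn-2-one | C#CCCC(C)=O | intermediate (not isolated)
17 | 2-methylhex-5-yn-2-ol | C#CCCC(C)(C)O | intermediate
18 | triethyl[(2-methylhex-5-yn-2-yl)oxy]silane | C#CCCC(C)(C)O[Si](CC)(CC)CC | intermediate
19 | {5-methyl-5-[(triethylsilyl)oxy]hex-1-yn-1-yl}lithium | [Li]C#CCCC(C)(C)O[Si](CC)(CC)CC | intermediate (not isolated)
20 | lithium 5-methyl-5-[(triethylsilyl)oxy]hex-1-yn-1-olate | [Li+].[O-]C#CCCC(C)(C)O[Si](CC)(CC)CC | intermediate (not isolated)
21 | triisopropyl({5-methyl-5-[(triethylsilyl)oxy]hex-1-yn-1-yl}oxy)silane | CC(C)[Si](C(C)C)(C(C)C)OC#CCCC(C)(C)O[Si](CC)(CC)CC | intermediate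
22 | 5-[2,4-bis(methoxymethoxy)-3-(3-methylbut-2-en-1-yl)phenyl]-2-(2-oxoethenyl)-4H-pyran-4-one (ketene) | O=C=Cc1cc(=O)c(-c2ccc(OCOC)c(CC=C(C)C)c2OCOC)co1 | intermediate (not isolated)
23 | 4-{5-[2,4-bis(methoxymethoxy)-3-(3-methylbut-2-en-1-yl)phenyl]-4-oxo-4H-pyran-2-yl}-2-{3-methyl-3-[(triethylsilyl)oxy]butyl}-3-[(triisopropylsilyl)oxy]cyclobut-2-en-1-one (racemic) | O=C1C(CCC(C)(C)O[Si](CC)(CC)CC)=C(O[Si](C(C)C)(C(C)C)C(C)C)C1c1cc(=O)c(-c2ccc(OCOC)c(CC=C(C)C)c2OCOC)co1 | intermediate (not isolated)
24 | (3E)-4-{5-[2,4-bis(methoxymethoxy)-3-(3-methylbut-2-en-1-yl)phenyl]-4-oxo-4H-pyran-2-yl}-2-{3-methyl-3-[(triethylsilyl)oxy]butyl}-3-[(triisopropylsilyl)oxy]buta-1,3-dien-1-one | O=C=C(CCC(C)(C)O[Si](CC)(CC)CC)/C(O[Si](C(C)C)(C(C)C)C(C)C)=C\c1cc(=O)c(-c2ccc(OCOC)c(CC=C(C)C)c2OCOC)co1 | intermediate (not isolated)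
25 | 3-[2,4-bis(methoxymethoxy)-3-(3-methylbut-2-en-1-yl)phenyl]-5-hydroxy-6-{3-methyl-3-[(triethylsilyl)oxy]butyl}-7-[(triisopropylsilyl)oxy]-4H-chromen-4-one | COCOc1ccc(-c2coc3cc(O[Si](C(C)C)(C(C)C)C(C)C)c(CCC(C)(C)O[Si](CC)(CC)CC)c(O)c3c2=O)c(OCOC)c1CC=C(C)C | intermediate
26 | 3-[2,4-bis(methoxymethoxy)-3-(3-methylbut-2-en-1-yl)phenyl]-5,7-dihydroxy-6-{3-methyl-3-[(triethylsilyl)oxy]butyl}-4H-chromen-4-one | COCOc1ccc(-c2coc3cc(O)c(CCC(C)(C)O[Si](CC)(CC)CC)c(O)c3c2=O)c(OCOC)c1CC=C(C)C | intermediate
27 | 3-[2,4-dihydroxy-3-(3-methylbut-2-en-1-yl)phenyl]-5,7-dihydroxy-6-(3-hydroxy-3-methylbutyl)-4H-chromen-4-one | CC(C)=CCc1c(O)ccc(-c2coc3cc(O)c(CCC(C)(C)O)c(O)c3c2=O)c1O | target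

## Step count and least certain steps

Total: 14 steps. Longest linear sequence: 9 steps (1, 2, 3, 6, 7, 8, 12, 13, 14).

**Step 12 (key step, proposed new method).**
- What may go wrong: the six-electron closure of 24 onto pyranone C3 may be too slow, so the ketene is lost to dimerisation, to adventitious water, or to acylation of the phenol already formed. Excitation of the pyranone, or decomposition of 23 on heating, may also compete.
- Fallback (known chemistry, leaves the pyranone platform): the established 3-iodochromone cross-coupling, with ring A made unambiguous by symmetry. It sets out from 5 and 7 and rejoins the route at 27.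
  - Mukaiyama hydration of 5 (Co(acac)2, PhSiH3, O2) should give 4-[2,6-bis(methoxymethoxy)phenyl]-2-methylbutan-2-ol F1.
  - Iridium-catalysed C–H borylation ([Ir(OMe)(cod)]2, 4,4'-di-tert-butyl-2,2'-bipyridine, B2pin2) should go to the only C–H without an ortho neighbour, para to the chain, giving 4-[2,6-bis(methoxymethoxy)-4-(4,4,5,5-tetramethyl-1,3,2-dioxaborolan-2-yl)phenyl]-2-methylbutan-2-ol F2.
  - H2O2/NaOH should convert it into 4-(3-hydroxy-3-methylbutyl)-3,5-bis(methoxymethoxy)phenol F3. Its hydroxyl is the future O1 and its two ortho positions are equivalent.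
  - Ortho-formylation (MgCl2, Et3N, paraformaldehyde) should give 2-hydroxy-5-(3-hydroxy-3-methylbutyl)-4,6-bis(methoxymethoxy)benzaldehyde F4.
  - MeMgBr should give racemic 4-[3-hydroxy-4-(1-hydroxyethyl)-2,6-bis(methoxymethoxy)phenyl]-2-methylbutan-2-ol F5, and MnO2 should give 1-[2-hydroxy-5-(3-hydroxy-3-methylbutyl)-4,6-bis(methoxymethoxy)phenyl]ethan-1-one F6.
  - Me2NCH(OMe)2 should give (E)-3-(dimethylamino)-1-[2-hydroxy-5-(3-hydroxy-3-methylbutyl)-4,6-bis(methoxymethoxy)phenyl]prop-2-en-1-one F7, and I2 should close it to 6-(3-hydroxy-3-methylbutyl)-3-iodo-5,7-bis(methoxymethoxy)-4H-chromen-4-one F8.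
  - Suzuki–Miyaura coupling of F8 with 7 (Pd(dppf)Cl2, K2CO3) should give 3-[2,4-bis(methoxymethoxy)-3-(3-methylbut-2-en-1-yl)phenyl]-6-(3-hydroxy-3-methylbutyl)-5,7-bis(methoxymethoxy)-4H-chromen-4-one F9, and dilute HCl in methanol should remove its four acetals to give 27.

**Step 6 (Suzuki–Miyaura coupling).**
- What may go wrong: S–O cleavage of the enol triflate or opening of the pyranone by the aqueous base, and protodeboronation of the electron-rich ortho-alkoxy boronate before transmetalation.
- Fallback: a base-free Negishi coupling. It sets out from 5 and rejoins at 11. Aryllithium 6, made as in step 3, is transmetalated with ZnCl2 to {2,4-bis(methoxymethoxy)-3-(3-methylbut-2-en-1-yl)phenyl}zinc chloride F10, which is coupled with 10 (Pd(PPh3)4, THF, 50 °C).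

**Step 7 (ester hydrolysis).**
- What may go wrong: conjugate addition of hydroxide at C6 of the pyranone with ring opening, in competition with acyl substitution.
- Fallback: the acid is unmasked by fluoride-induced elimination instead of hydroxide. It sets out from 8 and rejoins at 12.
  - Steglich esterification of 8 with 2-(trimethylsilyl)ethanol should give 2-(trimethylsilyl)ethyl 5-hydroxy-4-oxo-4H-pyran-2-carboxylate F11.
  - PhNTf2/Et3N should give 2-(trimethylsilyl)ethyl 4-oxo-5-{[(trifluoromethyl)sulfonyl]oxy}-4H-pyran-2-carboxylate F12.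
  - Coupling with 7 as in step 6 should give 2-(trimethylsilyl)ethyl 5-[2,4-bis(methoxymethoxy)-3-(3-methylbut-2-en-1-yl)phenyl]-4-oxo-4H-pyran-2-carboxylate F13.
  - Bu4NF in THF should release 12 after mild acidification.

**Step 8 (diazoketone formation).**
- What may go wrong: attack of the weakly nucleophilic silyl diazoalkane at the carbonate carbonyl of 13 or incomplete acylation, followed by O-methylation of regenerated 12.
- Fallback: the diazo group is introduced by transfer to a ketone instead of by acylation. It sets out from 12 and rejoins at 14.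
  - EDC and MeNHOMe·HCl should give 5-[2,4-bis(methoxymethoxy)-3-(3-methylbut-2-en-1-yl)phenyl]-N-methoxy-N-methyl-4-oxo-4H-pyran-2-carboxamide F14.
  - MeMgBr at −78 °C should give 2-acetyl-5-[2,4-bis(methoxymethoxy)-3-(3-methylbut-2-en-1-yl)phenyl]-4H-pyran-4-one F15.
  - LiN(SiMe3)2 and 2,2,2-trifluoroethyl trifluoroacetate should give 1-{5-[2,4-bis(methoxymethoxy)-3-(3-methylbut-2-en-1-yl)phenyl]-4-oxo-4H-pyran-2-yl}-4,4,4-trifluorobutane-1,3-dione F16.
  - 4-Acetamidobenzenesulfonyl azide, Et3N and water in MeCN should give 14 by detrifluoroacetylative diazo transfer.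

**Step 14 (final deprotection).**
- What may go wrong: acid-induced ionisation of the tertiary alcohol or protonation of the prenyl alkene, followed by ring closure onto a neighbouring phenol, in competition with acetal cleavage.
- Fallback: the acetals are removed without Brønsted acid, before the silyl groups. It sets out from 25 and rejoins at 27.
  - Me3SiOTf and 2,2'-bipyridyl in CH2Cl2 at 0 °C should convert the two aryl acetals into aryl silyl ethers, giving 3-[3-(3-methylbut-2-en-1-yl)-2,4-bis(trimethylsilyloxy)phenyl]-5-hydroxy-6-{3-methyl-3-[(triethylsilyl)oxy]butyl}-7-[(triisopropylsilyl)oxy]-4H-chromen-4-one F17. Any silylation of the chelated 5-OH is undone in the same work-up.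
  - Water in the work-up should hydrolyse F17 to 3-[2,4-dihydroxy-3-(3-methylbut-2-en-1-yl)phenyl]-5-hydroxy-6-{3-methyl-3-[(triethylsilyl)oxy]butyl}-7-[(triisopropylsilyl)oxy]-4H-chromen-4-one F18.
  - Bu4NF (3 equiv) with AcOH in THF at 25–40 °C should remove both remaining silyl groups to give 27.

## Further compounds

F1 | step 12 | 4-[2,6-bis(methoxymethoxy)phenyl]-2-methylbutan-2-ol | COCOc1cccc(OCOC)c1CCC(C)(C)O
F2 | step 12 | 4-[2,6-bis(methoxymethoxy)-4-(4,4,5,5-tetramethyl-1,3,2-dioxaborolan-2-yl)phenyl]-2-methylbutan-2-ol | COCOc1cc(B2OC(C)(C)C(C)(C)O2)cc(OCOC)c1CCC(C)(C)O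
F3 | step 12 | 4-(3-hydroxy-3-methylbutyl)-3,5-bis(methoxymethoxy)phenol | COCOc1cc(O)cc(OCOC)c1CCC(C)(C)O
F4 | step 12 | 2-hydroxy-5-(3-hydroxy-3-methylbutyl)-4,6-bis(methoxymethoxy)benzaldehyde | COCOc1cc(O)c(C=O)c(OCOC)c1CCC(C)(C)O
F5 | step 12 | 4-[3-hydroxy-4-(1-hydroxyethyl)-2,6-bis(methoxymethoxy)phenyl]-2-methylbutan-2-ol (racemic) | COCOc1cc(O)c(C(C)O)c(OCOC)c1CCC(C)(C)O
F6 | step 12 | 1-[2-hydroxy-5-(3-hydroxy-3-methylbutyl)-4,6-bis(methoxymethoxy)phenyl]ethan-1-one | COCOc1cc(O)c(C(C)=O)c(OCOC)c1CCC(C)(C)O
F7 | step 12 | (E)-3-(dimethylamino)-1-[2-hydroxy-5-(3-hydroxy-3-methylbutyl)-4,6-bis(methoxymethoxy)phenyl]prop-2-en-1-one | COCOc1cc(O)c(C(=O)/C=C/N(C)C)c(OCOC)c1CCC(C)(C)O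
F8 | step 12 | 6-(3-hydroxy-3-methylbutyl)-3-iodo-5,7-bis(methoxymethoxy)-4H-chromen-4-one | COCOc1cc2occ(I)c(=O)c2c(OCOC)c1CCC(C)(C)O
F9 | step 12 | 3-[2,4-bis(methoxymethoxy)-3-(3-methylbut-2-en-1-yl)phenyl]-6-(3-hydroxy-3-methylbutyl)-5,7-bis(methoxymethoxy)-4H-chromen-4-one | COCOc1ccc(-c2coc3cc(OCOC)c(CCC(C)(C)O)c(OCOC)c3c2=O)c(OCOC)c1CC=C(C)C
F10 | step 6 | {2,4-bis(methoxymethoxy)-3-(3-methylbut-2-en-1-yl)phenyl}zinc chloride | Cl[Zn]c1ccc(OCOC)c(CC=C(C)C)c1OCOC
F11 | step 7 | 2-(trimethylsilyl)ethyl 5-hydroxy-4-oxo-4H-pyran-2-carboxylate | C[Si](C)(C)CCOC(=O)c1cc(=O)c(O)co1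
F12 | step 7 | 2-(trimethylsilyl)ethyl 4-oxo-5-{[(trifluoromethyl)sulfonyl]oxy}-4H-pyran-2-carboxylate | C[Si](C)(C)CCOC(=O)c1cc(=O)c(OS(=O)(=O)C(F)(F)F)co1
F13 | step 7 | 2-(trimethylsilyl)ethyl 5-[2,4-bis(methoxymethoxy)-3-(3-methylbut-2-en-1-yl)phenyl]-4-oxo-4H-pyran-2-carboxylate | C[Si](C)(C)CCOC(=O)c1cc(=O)c(-c2ccc(OCOC)c(CC=C(C)C)c2OCOC)co1
F14 | step 8 | 5-[2,4-bis(methoxymethoxy)-3-(3-methylbut-2-en-1-yl)phenyl]-N-methoxy-N-methyl-4-oxo-4H-pyran-2-carboxamide | CON(C)C(=O)c1cc(=O)c(-c2ccc(OCOC)c(CC=C(C)C)c2OCOC)co1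
F15 | step 8 | 2-acetyl-5-[2,4-bis(methoxymethoxy)-3-(3-methylbut-2-en-1-yl)phenyl]-4H-pyran-4-one | CC(=O)c1cc(=O)c(-c2ccc(OCOC)c(CC=C(C)C)c2OCOC)co1
F16 | step 8 | 1-{5-[2,4-bis(methoxymethoxy)-3-(3-methylbut-2-en-1-yl)phenyl]-4-oxo-4H-pyran-2-yl}-4,4,4-trifluorobutane-1,3-dione | O=C(CC(=O)C(F)(F)F)c1cc(=O)c(-c2ccc(OCOC)c(CC=C(C)C)c2OCOC)co1
F17 | step 14 | 3-[3-(3-methylbut-2-en-1-yl)-2,4-bis(trimethylsilyloxy)phenyl]-5-hydroxy-6-{3-methyl-3-[(triethylsilyl)oxy]butyl}-7-[(triisopropylsilyl)oxy]-4H-chromen-4-one | C[Si](C)(C)Oc1ccc(-c2coc3cc(O[Si](C(C)C)(C(C)C)C(C)C)c(CCC(C)(C)O[Si](CC)(CC)CC)c(O)c3c2=O)c(O[Si](C)(C)C)c1CC=C(C)C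
F18 | step 14 | 3-[2,4-dihydroxy-3-(3-methylbut-2-en-1-yl)phenyl]-5-hydroxy-6-{3-methyl-3-[(triethylsilyl)oxy]butyl}-7-[(triisopropylsilyl)oxy]-4H-chromen-4-one | CC(C)=CCc1c(O)ccc(-c2coc3cc(O[Si](C(C)C)(C(C)C)C(C)C)c(CCC(C)(C)O[Si](CC)(CC)CC)c(O)c3c2=O)c1O
A1 | alternative 1 | (E)-3-[3-bromo-2,4-bis(methoxymethoxy)phenyl]-1-[2-hydroxy-5-(3-hydroxy-3-methylbutyl)-4,6-bis(methoxymethoxy)phenyl]prop-2-en-1-one | COCOc1ccc(/C=C/C(=O)c2c(O)cc(OCOC)c(CCC(C)(C)O)c2OCOC)c(OCOC)c1Br
A2 | alternative 1 | 3-[3-bromo-2,4-bis(methoxymethoxy)phenyl]-6-(3-hydroxy-3-methylbutyl)-5,7-bis(methoxymethoxy)chromen-4-one | COCOc1ccc(-c2coc3cc(OCOC)c(CCC(C)(C)O)c(OCOC)c3c2=O)c(OCOC)c1Br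
A3 | alternative 2 | 3,5-bis(methoxymethoxy)-4-[3-(methoxymethoxy)-3-methylbutyl]-2-(trimethylsilyl)phenyl trifluoromethanesulfonate | COCOc1cc(OS(=O)(=O)C(F)(F)F)c([Si](C)(C)C)c(OCOC)c1CCC(C)(C)OCOC
A4 | alternative 2 | methyl 2-[2,4-bis(methoxymethoxy)-3-(3-methylbut-2-en-1-yl)phenyl]-3-hydroxyprop-2-enoate | COC(=O)C(=CO)c1ccc(OCOC)c(CC=C(C)C)c1OCOC
A5 | alternative 2 | 3-[2,4-bis(methoxymethoxy)-3-(3-methylbut-2-enyl)phenyl]-6-[3-(methoxymethoxy)-3-methylbutyl]-5,7-bis(methoxymethoxy)chromen-4-one | COCOc1ccc(-c2coc3cc(OCOC)c(CCC(C)(C)OCOC)c(OCOC)c3c2=O)c(OCOC)c1CC=C(C)C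
A6 | alternative 3 | 3-[(1E)-4-diazo-3-oxobut-1-en-1-yl]-6-[3-(methoxymethoxy)-3-methylbutyl]-5,7-bis(methoxymethoxy)-4H-chromen-4-one | [N-]=[N+]=CC(=O)/C=C/c1coc2cc(OCOC)c(CCC(C)(C)OCOC)c(OCOC)c2c1=O
A7 | alternative 3 | triisopropyl[(5-methylhex-4-en-1-yn-1-yl)oxy]silane | CC(C)=CCC#CO[Si](C(C)C)(C(C)C)C(C)C
A8 | alternative 3 | 3-[2-hydroxy-3-(3-methylbut-2-enyl)-4-(triisopropylsilyloxy)phenyl]-6-[3-(methoxymethoxy)-3-methylbutyl]-5,7-bis(methoxymethoxy)chromen-4-one | CC(C)=CCc1c(O[Si](C(C)C)(C(C)C)C(C)C)ccc(-c2coc3cc(OCOC)c(CCC(C)(C)OCOC)c(OCOC)c3c2=O)c1O
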